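The numbers in the tables were computed for substances that don't exist, noise included.

1. Each small charge of E, a quarter of the whole, enters within 0.750 min, so I first ask which numbers must be known well to reach c_G at the end.

all flasks: Z 20 mM

| flask | E | remark | time |
|---|---|---|---|
| epsilon | 40 mM (in portions, 4) | the very flask that is asked about, followed so far; portions every 15 s |  |
| flask | 40.0 mM (in portions, 4) | the portions of E follow each other after 15 s, the first at the start | 15 min |

- epsilon (time / min: G / %, X / %): 0.500: 12, 0; 1.00: 18, 3; 2.50: 33, 14; 6.00: 31, 34

(scatter of a reading: 2 percentage points)

- equivalents of E to Z, everything else as given, that leave most G at 15 min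
- the amount of G then, in percent of the Z charged
- the amount of G with the amounts as given



2. My yardstick is the apparent (pseudo-first-order) half-life of G, the time G would take to halve if it went at the rate c_X rises between the last two readings, taken on the mean c_G: 3.88 min.

3. By the readings, the part of the charged Z not found in G or X stands at 35.0% at 6.00 min, and its fall between the last two readings gives an apparent half-life of 5.85 min. The time still to run holds 2.32 half-lives of G.

4. The feed matters little to this count because it is shorter than the half-life of G. An error of 2 percentage points in c_G at 6.00 min shifts the end by 0.4 points, and the same error in Z by 0.57 points. The scatter on the rise of c_X, however, moves the half-life between 3.40 min and 4.52 min, and so the end between 13.9% and 18.8%. That half-life is the number to know.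

5. Holding both half-lives, I let the G present decay while Z feeds in more, and I reckon 16.1% for the charge as given. I reckon no best equivalents of my own.

6. The forecast says “the given charge overshoots” and gives 24% (18% to 30%) for that charge, and 33% at 1.3 equiv for the best. My value for the given charge is lower.

7. This flask gives 16.6%, and its best is 28.2% at 0.914 equiv.

    Z + E → G + J (k = 0.170 /M/s)
    E + G → X + J (k = 0.160 /M/s)
    Z ⇌ Q (K = 2.50, k = 0.00110 /s)
    E + J ⇌ D, settled at all times (K = 690 /M)
    L ⇌ J, rate k5*(cs5 - [J]) while solid is left; crystals form when [J] > cs5 (solubility = 0.230 mM, k = 0.280 /s)

The count of 2.32 half-lives gave me 16.1% for this flask, and the forecast stands 7.4 points above what it holds. For a reading of the same flask at 10 min, I count 1.03 of my half-lives of G from 6.00 min, and the same sum gives 24.4%. That neighbouring reading holds c_G at 23.9%.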